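Readings and results stem from a simulated flask from invented constants.

The constants are hidden at first, so I start from what needs none of them: the charges and the rows of flask alpha, which is the flask asked about.

| flask | substrate | partner | free catalyst | added ligand | remark |
|---|---|---|---|---|---|
| alpha | 0.80 M | 0.40 M | 2.1 mM | 6.6 mM | the very flask that is asked about, followed so far |
| flask | 0.80 M | 0.400 M | 2.1 mM | 6.6 mM |  |

alpha run (percent of the substrate charged)

| time / min | product / % |
|---|---|
| 0.667 | 0.8 |
| 1.33 | 3.2 |
| 3.00 | 5.6 |
| 8.00 | 12.7 |

(scatter of a reading: 0.5 percentage points)

- apparent order in free catalyst when 30 % of the substrate are converted (percent change of the rate of making product for one percent more free catalyst charged)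
- apparent order in partner when 30 % of the substrate are converted (percent change of the rate of making product for one percent more partner charged)

Each round on the list of suspects takes one partner and gives one product, so the rate of partner use divided by the rate of making product is one. Time drops out, and the partner left can be read from the conversion. Flask alpha holds twice as much substrate as partner, which makes partner the limiting reagent. At 30 % conversion 0.160 M of partner is left, and partner charged over partner left comes to 2.50. I call this the lever: the percent by which the partner left at that conversion rises for one percent more partner charged.

Reading down the rows, the lever is 1.02 in the first row and 1.34 in the last. The pace from the second row to the third, divided by the pace from the third to the last, is 1.01, so the rows show no slowing beyond their scatter. My rule, at the same conversion and with the other steps held unchanged, is that the order in partner charged equals the lever times the share of the round's time spent waiting for partner. That share looks small at the charge and grows as partner falls. I guess a quarter at 30 % conversion, which gives 0.625.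

The forecast gives 1.15 in free catalyst and 0.4 in partner, saying “the partner order is about 0.4, but this is poorly defined”. My figure for partner stands higher.

The flask gives 1.0 in free catalyst, within the forecast's margin, and 0.66 in partner, 1.65 times the forecast's value.

    substrate + free catalyst → catalyst intermediate A (k = 0.538 M⁻¹ s⁻¹)
    catalyst intermediate A → catalyst intermediate B (k = 0.716 s⁻¹)
    partner + catalyst intermediate B → catalyst intermediate C (k = 1.78 M⁻¹ s⁻¹)
    catalyst intermediate C ⇌ catalyst intermediate D (K = 3.00, k = 0.559 s⁻¹)
    catalyst intermediate D → free catalyst + product (k = 52.3 s⁻¹)
    free catalyst + added ligand ⇌ idle complex, settled at all times (K = 170 M⁻¹)

Divided by the lever, the order in partner leaves a share of 0.264. Per catalyst intermediate B, the step with partner runs at 43 min⁻¹ with partner as charged, so at 17.1 min⁻¹ at 30 % conversion in flask alpha, slower than the 34 min⁻¹ at which catalyst intermediate C turns into catalyst intermediate D. At 25.0 min, with 31 % of the partner left, flask alpha holds 30.3 % of its catalyst as intermediate B against 12.0 % as intermediate C.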